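## Analysis of the target

The target is a spiro[5.5]undecane of the chamigrane type, numbered here so that ring A is C1 (exocyclic methylidene), C2, C3, C4 (CHBr), C5 (CMe2) and C6 (spiro), and ring B is C6, C7, C8, C9 (C(OH)CH3), C10 (CHBr) and C11. It has four stereocentres, C4 (S), C6 (R), C9 (R) and C10 (R), and C6 is stereogenic only because both rings are unsymmetrical, so its configuration is defined by which α-carbon of ring B carries bromine. In ring B the hydroxyl and the bromine are trans and both equatorial in the chair that keeps C5 equatorial and C1 axial, with the C9 methyl axial; the C10 bromine is cis to C5, the hydroxyl is cis to C1, and the C4 bromine lies on the face of ring A that carries C11. The sensitive groups are the neopentyl secondary bromide at C4 (ionization invites Wagner–Meerwein shifts), the β-bromo tertiary alcohol (epoxide closure or elimination with base) and the 1,1-disubstituted alkene (acid and electrophiles). The synthesis is hard because of the vicinal fully substituted carbons C5 and C6, a bromine on a neopentyl carbon, a trans-diequatorial bromohydrin that anti addition to a ring B alkene does not give directly, and two stereochemical units (C4 on one side, C6/C9/C10 on the other) that are too far apart to control each other. The strategy rests on C1 and C5, the two ring A neighbours of C6: C=CH2 and CMe2 can both be traced back to C=O, which turns ring A into cyclohexane-1,3-dione with C6 as its C2. A ketone at C9 is then β to C6 through both C7–C8 and C11–C10, so ring B is the product of two conjugate additions of that one carbon.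

## Retrosynthetic reasoning

**16 to 15 (C9–CH3).** The tertiary carbinol is cut at its methyl group. This exposes a ring B ketone whose α-carbon already carries the C10 bromine. The forward step must deliver methyl axially to a chair with equatorial bromine, which gives the trans-diequatorial bromohydrin that alkene addition cannot give directly.

**15 to 14 to 13 (C10–Br).** The bromine is removed through the silyl enol ether 14. In 13 ring B is locally symmetric and C6 is not stereogenic. Choosing C10 over C8 therefore creates C6, and this must be done by a chiral lithium amide because C4 is too remote to decide it. The C10 configuration follows from the chair: equatorial bromine, cis to C5, is the stable epimer.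

**13 to 12 to 11 (one C5–CH3).** One methyl of the gem-dimethyl group is cut, leading to a tertiary β-bromo alcohol. The forward step is an ionizing methyl transfer from a methyltitanium reagent. Such reagents also attack ketones and acetals, so the ring B carbonyl is held as the secondary alcohol (11, 12) across this step and restored in 13.

**11 to 10 to 9 to 8 (second C5–CH3 and ring B oxidation level).** The second methyl is cut back to the α-bromoketone 8, through methyl addition to a carbonyl. The ring B carbonyl is masked as a dioxolane while nucleophiles and bases are used (9, 8), then exchanged for the alcohol (10, 11).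

**8 to 7 (C4–Br).** The bromine sits α to the C5 carbonyl, and C4 is the only enolizable position of 7. Because 7 is achiral, the forward step needs an enantioselective catalyst. This sets the one stereocentre that ring B cannot influence.

**7 to 6 to 5 (C1=CH2 and protection).** The methylidene comes from one of the two ring A carbonyls of 6. They are homotopic, so only mono- versus bis-olefination has to be controlled. 6 is the trione 5 with its unhindered ring B ketone masked.

**5 to 1 and 3 (C6–C7 and C6–C11).** Both bonds from C6 into ring B are β to the C9 carbonyl. Cutting them gives the dione 1 and the dienone 3, the latter released from 2, with the mono-adduct 4 in between. This cut is chosen because it removes the quaternary spiro carbon and a whole ring in one operation from two achiral pieces, with no stereochemistry to control. All stereocentres are left to later reagent-controlled steps.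

## Alternatives that were turned down

Alternative 1: Ring B is traced to 4-methylcyclohex-3-ene-1,1-dicarboxylic acid A2. The forward key step is a catalytic enantioselective bromolactonization, in which one of the two enantiotopic carboxyl groups attacks the methyl-bearing alkene carbon anti to the bromonium ion and gives the bridged bromolactone A1.
- For it: C9, C10 and the future spiro carbon are set in one catalytic step, the trans Br/O relation is inherent, and the lactone ties the oxygen to the carboxyl carbon that must become C1, which matches the target. On ring B this is stronger than the chosen route, which needs three steps and a stoichiometric chiral base.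
- Against it: ring A is entirely missing after the key step. Both carboxyl carbons must be turned into C1 and C5 by C–C bond formation at neopentyl positions, and the C2–C3–C4 chain with its bromide must be added and the ring closed, all while a base-sensitive bromolactone is carried. The CMe2/CHBr problem is untouched.
- Comparison: the chosen route has the full carbon skeleton after step 1 and spends its steps only on functional groups.

Alternative 2: The bond from C6 to the ring B CH2 next to the future CHBr is cut by a retro-Claisen step. This leads to the fused 2-methyl-2-vinyl dihydropyran A4, whose carbinol centre would come from (R)-linalool A5. In the forward key step, heating A4 contracts the oxacycle by a [3,3] shift to the spiro ketone A3.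
- For it: chirality is transferred from a cheap chiral-pool alcohol to the quaternary carbon through a cyclic transition state. Ring A already carries CMe2 and CHBr, so no cationic methylation is needed late; on that point it is stronger than the chosen route.
- Against it: A4 needs a hindered tertiary allylic enol ether and already contains the neopentyl bromide, which must survive a high-temperature rearrangement. A3 then needs methylenation of a ketone flanked by C6 and, one carbon on, by CMe2. The bromohydrin would have to come from the ring B alkene, where anti addition through the favoured chair does not lead cleanly to the diequatorial Br/OH pattern, and the exocyclic alkene competes for the bromine donor.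
- Comparison: the chosen route makes the bromohydrin from a ketone, where the equatorial bromine is the stable epimer and the methyl is delivered axially.

Alternative 3: The C6–C1 bond is cut, leading to the para-substituted phenol A7 with a terminal alkyne. In the forward key step a cationic gold catalyst with a phosphine ligand activates the alkyne, and the phenol attacks through its para carbon (6-exo-dig) to give the spiro dienone A6.
- For it: ring A, including the exocyclic methylidene, closes in one atom-economical catalytic step. The gem-dimethyl group is made earlier by ordinary enolate methylation, so the cationic methylation of the chosen route is avoided; on that point it is stronger.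
- Against it: A6 still lacks the C6 stereocentre. Both enone double bonds must be reduced without touching the exocyclic alkene or the C–Br bond, which only brings the material to the ketone 13 of the chosen route, so the ring B work is the same or longer. The acyclic neopentyl bromide of A7, next to a benzylic quaternary carbon, must be made as a single enantiomer and is prone to aryl participation. Ipso attack has to win over ortho attack at a para carbon that carries a quaternary substituent.
- Comparison: the chosen route reaches 13 from commercial materials in nine steps and has no aromatic ring to reduce.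

Key step: step 1

Assumption: 1,5-dichloropentan-3-one is taken as a catalogue compound, the catalyst enantiomer that gives 8 in step 4 is chosen by trial, and the sense of induction in step 10 is assigned by analogy with 4-tert-butylcyclohexanone, the antipodal base being used if the analogy does not carry over.

## Route

Step 1
Reactants: 1 cyclohexane-1,3-dione; 2 1,5-dichloropentan-3-one
Product: 5 spiro[5.5]undecane-1,5,9-trione, via penta-1,4-dien-3-one 3 (not isolated), via 2-(3-oxopent-4-enyl)cyclohexane-1,3-dione 4 (not isolated)
Conditions: K2CO3 (3.5 equiv), MeCN (0.05 M), 2 added over 6 h at 0 °C, then 40 °C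
Reagents that add atoms: none
Why: Carbonate deprotonates 1 and strips HCl from 2 by E1cB elimination, so the dienone 3 is released slowly and never accumulates. The soft enolate of 1 adds through its central carbon to 3 (Michael addition), and the still acidic 2-substituted dione 4 is deprotonated again and adds through the same carbon to the second vinyl ketone. This second addition is a 6-endo-trig closure that forms ring B as a cyclohexanone and makes C6 quaternary; ring A is carried in from 1. The closest known reaction type is the double Michael spiroannulation of cyclic 1,3-dicarbonyl compounds with divinyl ketones. No stereocentre is formed, since 5 is achiral. The step needs C- over O-alkylation, which conjugate acceptors give because O-adducts revert, and ring closure over a second intermolecular addition, which dilution and the low standing concentration of 3 favour. A non-nucleophilic base in an aprotic solvent avoids retro-Claisen opening of the 2,2-disubstituted dione.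

Step 2
Reactants: 5 spiro[5.5]undecane-1,5,9-trione
Product: 6 9,9-(ethylenedioxy)spiro[5.5]undecane-1,5-dione (ring B ketone as its 1,3-dioxolane)
Conditions: TMSOCH2CH2OTMS (1.1 equiv), TMSOTf (5 mol%), CH2Cl2, −78 °C; pyridine quench
Reagents that add atoms: 1,2-bis(trimethylsilyloxy)ethane, C[Si](C)(C)OCCO[Si](C)(C)C
Why: Noyori ketalization under kinetic control: the unhindered ring B ketone reacts, while the two ring A carbonyls are neopentylic, flanked by the quaternary C6. The aprotic conditions avoid the acid-catalysed ring opening that 2,2-disubstituted 1,3-diones suffer with free glycol.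

Step 3
Reactants: 6 9,9-(ethylenedioxy)spiro[5.5]undecane-1,5-dione
Product: 7 9,9-(ethylenedioxy)-1-methylidenespiro[5.5]undecan-5-one
Conditions: Ph3PCH3Br (1.05 equiv), KN(SiMe3)2 (1.0 equiv), THF, −78 °C to rt
Reagents that add atoms: methyltriphenylphosphonium bromide, C[P+](c1ccccc1)(c1ccccc1)c1ccccc1.[Br-]
Why: Wittig methylenation; the two ring A carbonyls of 6 are homotopic, so only mono- versus bis-olefination matters. One equivalent of ylide should stop at 7 because the remaining ketone has lost the activating second carbonyl and is neopentylic.

Step 4
Reactants: 7 9,9-(ethylenedioxy)-1-methylidenespiro[5.5]undecan-5-one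
Product: 8 (4S)-4-bromo-9,9-(ethylenedioxy)-1-methylidenespiro[5.5]undecan-5-one
Conditions: trans-4,5-diphenylimidazolidine (20 mol%; the enantiomer that gives the 4S bromoketone), PhCO2H (20 mol%), 4,4-dibromo-2,6-di-tert-butylcyclohexa-2,5-dienone (1.05 equiv), THF, −20 °C
Reagents that add atoms: 4,4-dibromo-2,6-di-tert-butylcyclohexa-2,5-dienone, CC(C)(C)C1=CC(Br)(Br)C=C(C(C)(C)C)C1=O
Why: Enamine-catalysed enantioselective α-bromination of a cyclic ketone: C4 is the only enolizable position, the C2-symmetric amine shields one face of the enamine, and the mild bromine donor leaves the 1,1-disubstituted alkene alone. The ketone is hindered, so a long reaction time is expected, and 8 is used at once because α-bromoketones racemize through the enol.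

Step 5
Reactants: 8 (4S)-4-bromo-9,9-(ethylenedioxy)-1-methylidenespiro[5.5]undecan-5-one
Product: 9 (4S,5R)-4-bromo-9,9-(ethylenedioxy)-5-methyl-1-methylidenespiro[5.5]undecan-5-ol (OH cis to Br)
Conditions: MeLi, CeCl3 (dried), THF, −78 °C; AcOH quench at −78 °C
Reagents that add atoms: methyllithium, [Li]C (used as methylcerium dichloride, C[Ce](Cl)Cl)
Why: Organocerium 1,2-addition, which adds to enolizable α-haloketones without deprotonation or attack on the halide. Methyl should enter anti to the C–Br bond (polar Felkin–Anh or Cornforth control), so the 5R epimer is expected; the C5 configuration is in any case erased in step 8.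

Step 6
Reactants: 9 (4S,5R)-4-bromo-9,9-(ethylenedioxy)-5-methyl-1-methylidenespiro[5.5]undecan-5-ol
Product: 10 (4S,5R)-4-bromo-5-hydroxy-5-methyl-1-methylidenespiro[5.5]undecan-9-one
Conditions: PPTS (0.2 equiv), acetone/H2O (5:1), 45 °C
Reagents that add atoms: water, O
Why: Mild acid hydrolysis of the dioxolane, needed because acetals are themselves methylated by methyltitanium chlorides. PPTS should neither ionize the β-bromo tertiary alcohol nor isomerize the exocyclic alkene.

Step 7
Reactants: 10 (4S,5R)-4-bromo-5-hydroxy-5-methyl-1-methylidenespiro[5.5]undecan-9-one
Product: 11 (4S,5R)-4-bromo-5-methyl-1-methylidenespiro[5.5]undecane-5,9-diol (both C9 epimers, carried together)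
Conditions: NaBH4, MeOH, −20 °C
Reagents that add atoms: none
Why: Borohydride reduction parks the ring B carbonyl at the alcohol level, where it survives step 8 as a secondary titanium alkoxide. The C9 configuration is immaterial because step 9 returns the ketone.

Step 8
Reactants: 11 (4S,5R)-4-bromo-5-methyl-1-methylidenespiro[5.5]undecane-5,9-diol
Product: 12 (4S)-4-bromo-5,5-dimethyl-1-methylidenespiro[5.5]undecan-9-ol (both C9 epimers)
Conditions: Me2TiCl2 (5 equiv, from Me2Zn and TiCl4), CH2Cl2, −78 °C to 0 °C
Reagents that add atoms: dimethylzinc, C[Zn]C (methyl source, acting as dimethyltitanium dichloride, C[Ti](C)(Cl)Cl)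
Why: Proposed new method: the tertiary C5–O–Ti bond of the titanium alkoxide ionizes, the bromine on C4 (gauche to the leaving oxygen, so bridging only once the cation has formed) closes to a bromonium ion that keeps the C4 configuration and holds back 1,2-shifts from C6, and methyl is transferred from titanium to the tertiary carbon so that C5 becomes CMe2, while the secondary alkoxide at C9 does not ionize; the closest known reaction type is the Reetz methylation of tertiary alcohols and geminal dimethylation of ketones with Me2TiCl2, known also next to quaternary carbons, together with the retention seen in solvolysis of β-bromoalkyl derivatives.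

Step 9
Reactants: 12 (4S)-4-bromo-5,5-dimethyl-1-methylidenespiro[5.5]undecan-9-ol
Product: 13 (4S)-4-bromo-5,5-dimethyl-1-methylidenespiro[5.5]undecan-9-one
Conditions: Dess–Martin periodinane, NaHCO3, CH2Cl2, 0 °C to rt
Reagents that add atoms: none
Why: Dess–Martin oxidation of the secondary alcohol under buffered conditions; both C9 epimers give the same ketone, in which ring B is again locally symmetric and C4 is the only stereocentre.

Step 10
Reactants: 13 (4S)-4-bromo-5,5-dimethyl-1-methylidenespiro[5.5]undecan-9-one
Product: 14 (4S,6R)-4-bromo-5,5-dimethyl-1-methylidene-9-(trimethylsilyloxy)spiro[5.5]undec-9-ene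
Conditions: (S,S)-bis(1-phenylethyl)amine, n-BuLi, LiCl, TMSCl (internal quench), THF, −100 °C
Reagents that add atoms: chlorotrimethylsilane, C[Si](C)(C)Cl
Why: Group-selective deprotonation of a 4,4-disubstituted cyclohexanone by a chiral lithium amide with internal silyl quench (Simpkins-type desymmetrization). Ring B is locked with CMe2 equatorial and C1 axial, and the base should remove the axial proton at C10 in preference to that at C8. This choice creates the C6 stereocentre as 6R; the C4 centre is too remote to override the reagent.

Step 11
Reactants: 14 (4S,6R)-4-bromo-5,5-dimethyl-1-methylidene-9-(trimethylsilyloxy)spiro[5.5]undec-9-ene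
Product: 15 (4S,6R,10R)-4,10-dibromo-5,5-dimethyl-1-methylidenespiro[5.5]undecan-9-one
Conditions: NBS (1.0 equiv), NaHCO3, THF, −78 °C
Reagents that add atoms: N-bromosuccinimide, O=C1CCC(=O)N1Br
Why: Electrophilic bromination of a silyl enol ether, far faster than attack on the 1,1-disubstituted alkene. Bromine should enter anti to the axial C1 substituent of C6 and end equatorial and cis to C5; this is also the thermodynamic C10 epimer, because an axial bromine would be 1,3-diaxial to ring A, so 10R is expected.

Step 12
Reactants: 15 (4S,6R,10R)-4,10-dibromo-5,5-dimethyl-1-methylidenespiro[5.5]undecan-9-one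
Product: 16 (4S,6R,9R,10R)-4,10-dibromo-5,5,9-trimethyl-1-methylidenespiro[5.5]undecan-9-ol (target)
Conditions: MeAl(OAr)2 (Ar = 2,6-di-tert-butyl-4-methylphenyl; 3 equiv, from Me3Al and 2 ArOH), toluene, −78 °C; then MeLi (3 equiv), −78 °C; water quench
Reagents that add atoms: methyllithium, [Li]C
Why: Yamamoto's bulky aluminium phenoxide binds the carbonyl on its equatorial side and forces methyllithium to attack axially. This should give axial methyl and equatorial hydroxyl trans to the equatorial bromine, that is 9R. The trans-diequatorial alkoxide cannot close to an epoxide without a ring flip that would put CMe2 axial.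

## Compound list

1 | cyclohexane-1,3-dione | O=C1CCCC(=O)C1 | starting material
2 | 1,5-dichloropentan-3-one | ClCCC(=O)CCCl | starting material
3 | penta-1,4-dien-3-one | C=CC(=O)C=C | intermediate
4 | 2-(3-oxopent-4-enyl)cyclohexane-1,3-dione | C=CC(=O)CCC1C(=O)CCCC1=O | intermediate
5 | spiro[5.5]undecane-1,5,9-trione | O=C1CCC2(CC1)C(=O)CCCC2=O | intermediate
6 | 9,9-(ethylenedioxy)spiro[5.5]undecane-1,5-dione | O=C1CCCC(=O)C12CCC3(CC2)OCCO3 | intermediate
7 | 9,9-(ethylenedioxy)-1-methylidenespiro[5.5]undecan-5-one | C=C1CCCC(=O)C12CCC3(CC2)OCCO3 | intermediate
8 | (4S)-4-bromo-9,9-(ethylenedioxy)-1-methylidenespiro[5.5]undecan-5-one | C=C1CC[C@H](Br)C(=O)C12CCC3(CC2)OCCO3 | intermediate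
9 | (4S,5R)-4-bromo-9,9-(ethylenedioxy)-5-methyl-1-methylidenespiro[5.5]undecan-5-ol | C=C1CC[C@H](Br)[C@](C)(O)C12CCC3(CC2)OCCO3 | intermediate
10 | (4S,5R)-4-bromo-5-hydroxy-5-methyl-1-methylidenespiro[5.5]undecan-9-one | C=C1CC[C@H](Br)[C@](C)(O)C12CCC(=O)CC2 | intermediate
11 | (4S,5R)-4-bromo-5-methyl-1-methylidenespiro[5.5]undecane-5,9-diol, C9 epimers | C=C1CC[C@H](Br)[C@](C)(O)C12CCC(O)CC2 | intermediate
12 | (4S)-4-bromo-5,5-dimethyl-1-methylidenespiro[5.5]undecan-9-ol, C9 epimers | C=C1CC[C@H](Br)C(C)(C)C12CCC(O)CC2 | intermediate
13 | (4S)-4-bromo-5,5-dimethyl-1-methylidenespiro[5.5]undecan-9-one | C=C1CC[C@H](Br)C(C)(C)C12CCC(=O)CC2 | intermediate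
14 | (4S,6R)-4-bromo-5,5-dimethyl-1-methylidene-9-(trimethylsilyloxy)spiro[5.5]undec-9-ene | C=C1CC[C@H](Br)C(C)(C)[C@@]12CCC(O[Si](C)(C)C)=CC2 | intermediate
15 | (4S,6R,10R)-4,10-dibromo-5,5-dimethyl-1-methylidenespiro[5.5]undecan-9-one | C=C1CC[C@H](Br)C(C)(C)[C@@]12CCC(=O)[C@H](Br)C2 | intermediate
16 | (4S,6R,9R,10R)-4,10-dibromo-5,5,9-trimethyl-1-methylidenespiro[5.5]undecan-9-ol | C=C1CC[C@H](Br)C(C)(C)[C@@]12CC[C@@](C)(O)[C@H](Br)C2 | target

## Step count and least certain steps

Total step count: 12. Longest linear sequence: 12 steps (from 1 and 2 to 16).

**Step 8 (proposed new method).** Most likely failure: the ionization takes another course. A 1,2-shift of a ring B carbon from C6 would give an allylic cation with ring expansion; proton loss would give a vinylic or allylic bromide; methyl could attack C4 with bromine migration; or the cation could be captured by the exocyclic alkene. The cause is a tertiary cation next to a quaternary carbon that bears a vinyl group. The fallback uses known reactions only, sets out from 7 and returns at 13, so it replaces steps 4 to 9. In it the roles of the two functionalized ring A carbons of 7 are exchanged: its methylidene carbon becomes C5 and its carbonyl carbon becomes C1. Allylic oxidation of 7 (SeO2 cat., t-BuOOH, CH2Cl2) should give racemic 9,9-(ethylenedioxy)-4-hydroxy-5-methylidenespiro[5.5]undecan-1-one F1, and Dess–Martin oxidation then gives 9,9-(ethylenedioxy)-5-methylidenespiro[5.5]undecane-1,4-dione F2. Corey–Bakshi–Shibata reduction ((S)-methyl oxazaborolidine, catecholborane, −78 °C), which should take the enone carbonyl before the neopentyl C1 ketone, gives (4R)-9,9-(ethylenedioxy)-4-hydroxy-5-methylidenespiro[5.5]undecan-1-one F3. Hydroxyl-directed Simmons–Smith cyclopropanation (Et2Zn, CH2I2) gives the (4R)-spiro-cyclopropyl carbinol F4, in which C5 carries a CH2–CH2 bridge. Hydrogenolysis of the distal cyclopropane bond (H2, PtO2, AcOH), with the neopentyl C1 ketone slow to reduce, gives (4R)-9,9-(ethylenedioxy)-4-hydroxy-5,5-dimethylspiro[5.5]undecan-1-one F5. Methylenation of the hindered C1 ketone (excess Ph3P=CH2, toluene, 90 °C) gives (4R)-9,9-(ethylenedioxy)-5,5-dimethyl-1-methylidenespiro[5.5]undecan-4-ol F6. Appel bromination (CBr4, PPh3), a displacement with inversion that is slow at this neopentyl carbinol and competes with elimination, gives (4S)-4-bromo-9,9-(ethylenedioxy)-5,5-dimethyl-1-methylidenespiro[5.5]undecane F7. PPTS in aqueous acetone removes the ketal and returns the material to the route at 13.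

**Step 1 (key step).** Most likely failure: the second conjugate addition occurs between molecules instead of within 4, or the dienone polymerizes, because 4 carries both a nucleophile and an acceptor and 3 is very reactive. The fallback runs from 1 to 5 by a cycloaddition instead of two conjugate additions. Condensation of 1 with formaldehyde (paraformaldehyde, catalytic L-proline) releases 2-methylidenecyclohexane-1,3-dione F8 in the presence of 2-(trimethylsilyloxy)buta-1,3-diene. The Diels–Alder reaction, with the usual para orientation, gives 9-(trimethylsilyloxy)spiro[5.5]undec-8-ene-1,5-dione F9, and dilute acid hydrolysis gives 5.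

**Step 4.** Most likely failure: slow condensation of the catalyst with the neopentyl ketone, giving low conversion, and loss of enantiomeric purity by enolization of the product. The fallback runs from 7 to 8 through oxygen instead of bromine. LiN(iPr)2 and TBSCl give the enol ether 5-(tert-butyldimethylsilyloxy)-9,9-(ethylenedioxy)-1-methylidenespiro[5.5]undec-4-ene F10. Shi epoxidation (fructose-derived ketone or its antipode as the required face demands, Oxone (KHSO5), K2CO3 buffer) and mild aqueous acid work-up give (4R)-9,9-(ethylenedioxy)-4-hydroxy-1-methylidenespiro[5.5]undecan-5-one F11. Tf2O and 2,6-lutidine at −78 °C give (4R)-9,9-(ethylenedioxy)-1-methylidene-5-oxospiro[5.5]undecan-4-yl trifluoromethanesulfonate F12. One equivalent of Bu4NBr at −40 °C displaces the triflate with inversion and returns to the route at 8.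

**Step 10.** Most likely failure: poor discrimination between the two α-methylenes, because the base meets a 4,4-disubstituted ring with an axial substituent near the protons it must remove and a possibly mismatched C4 centre. The result would be the C6 epimer. The fallback runs from 13 directly to 15 by amine-catalysed desymmetrizing α-bromination with 4,5-diphenylimidazolidine and the dibromodienone of step 4. This moves the stereo-determining event from proton removal to bromination of a chiral enamine on an unhindered ketone. It makes no compound outside the list and is entered as F0.

**Step 12.** Most likely failure: poor facial selectivity (equatorial attack gives the cis Br/OH epimer), or bromine–lithium exchange and enolization of the α-bromoketone. The fallback runs from 15 to 16 and builds the carbinol in two stages, the C–C bond first and a C–H bond second, so that the selectivity comes from the nucleophile itself. Dimethylsulfonium methylide (Me3SI, KN(SiMe3)2, THF, −20 °C), a small ylide that adds to cyclohexanones axially and irreversibly, should close to the spiro-epoxide F13, in which the new CH2 is axial and the oxygen is equatorial and trans to the C10 bromine. LiAlH4 (Et2O, −20 °C) should then open the epoxide at its CH2 terminus, which is much faster than reduction of a hindered secondary cyclohexyl bromide, and give 16 with axial methyl and equatorial hydroxyl.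

## Further compounds

F1 | step 8 | 9,9-(ethylenedioxy)-4-hydroxy-5-methylidenespiro[5.5]undecan-1-one (racemic) | C=C1C(O)CCC(=O)C12CCC3(CC2)OCCO3
F2 | step 8 | 9,9-(ethylenedioxy)-5-methylidenespiro[5.5]undecane-1,4-dione | C=C1C(=O)CCC(=O)C12CCC3(CC2)OCCO3
F3 | step 8 | (4R)-9,9-(ethylenedioxy)-4-hydroxy-5-methylidenespiro[5.5]undecan-1-one | C=C1[C@H](O)CCC(=O)C12CCC3(CC2)OCCO3
F4 | step 8 | (4R)-spiro-cyclopropyl carbinol (C5 of F3 as a spiro cyclopropane) | O=C1CC[C@@H](O)C2(CC2)C13CCC4(CC3)OCCO4
F5 | step 8 | (4R)-9,9-(ethylenedioxy)-4-hydroxy-5,5-dimethylspiro[5.5]undecan-1-one | O=C1CC[C@@H](O)C(C)(C)C12CCC3(CC2)OCCO3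
F6 | step 8 | (4R)-9,9-(ethylenedioxy)-5,5-dimethyl-1-methylidenespiro[5.5]undecan-4-ol | C=C1CC[C@@H](O)C(C)(C)C12CCC3(CC2)OCCO3
F7 | step 8 | (4S)-4-bromo-9,9-(ethylenedioxy)-5,5-dimethyl-1-methylidenespiro[5.5]undecane | C=C1CC[C@H](Br)C(C)(C)C12CCC3(CC2)OCCO3
F8 | step 1 | 2-methylidenecyclohexane-1,3-dione | C=C1C(=O)CCCC1=O
F9 | step 1 | 9-(trimethylsilyloxy)spiro[5.5]undec-8-ene-1,5-dione | C[Si](C)(C)OC1=CCC2(CC1)C(=O)CCCC2=O
F10 | step 4 | 5-(tert-butyldimethylsilyloxy)-9,9-(ethylenedioxy)-1-methylidenespiro[5.5]undec-4-ene | C=C1CCC=C(O[Si](C)(C)C(C)(C)C)C12CCC3(CC2)OCCO3
F11 | step 4 | (4R)-9,9-(ethylenedioxy)-4-hydroxy-1-methylidenespiro[5.5]undecan-5-one | C=C1CC[C@@H](O)C(=O)C12CCC3(CC2)OCCO3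
F12 | step 4 | (4R)-9,9-(ethylenedioxy)-1-methylidene-5-oxospiro[5.5]undecan-4-yl trifluoromethanesulfonate | C=C1CC[C@@H](OS(=O)(=O)C(F)(F)F)C(=O)C12CCC3(CC2)OCCO3
F0 | step 10 | none | none
F13 | step 12 | (4S,6R,9S,10R)-4,10-dibromo-5,5-dimethyl-1-methylidenespiro[5.5]undecane-9-spiro-2'-oxirane (oxygen equatorial, trans to the C10 bromine) | C=C1CC[C@H](Br)C(C)(C)[C@@]12CC[C@@]3(OC3)[C@H](Br)C2
A1 | alternative 1 | 6-bromo-1-methyl-3-oxo-2-oxabicyclo[2.2.2]octane-4-carboxylic acid | OC(=O)[C@@]12CC[C@@](C)(OC1=O)[C@H](Br)C2
A2 | alternative 1 | 4-methylcyclohex-3-ene-1,1-dicarboxylic acid | CC1=CCC(CC1)(C(=O)O)C(=O)O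
A3 | alternative 2 | (2S,6S)-2-bromo-1,1,9-trimethylspiro[5.5]undec-8-en-5-one | O=C1CC[C@H](Br)C(C)(C)[C@@]12CCC(C)=CC2
A4 | alternative 2 | (2R,6S)-6-bromo-2-ethenyl-2,5,5-trimethyl-3,4,5,6,7,8-hexahydro-2H-chromene | C=C[C@@]1(C)CCC2=C(O1)CC[C@H](Br)C2(C)C
A5 | alternative 2 | (R)-linalool | C=C[C@](C)(O)CCC=C(C)C
A6 | alternative 3 | (2S)-2-bromo-1,1-dimethyl-5-methylidenespiro[5.5]undeca-7,10-dien-9-one | C=C1CC[C@H](Br)C(C)(C)C12C=CC(=O)C=C2
A7 | alternative 3 | 4-[(3S)-3-bromo-2-methylhept-6-yn-2-yl]phenol | C#CCC[C@H](Br)C(C)(C)c1ccc(O)cc1
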